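**Retrosynthetic overview**
1. The α-methylene lactone is closed last by oxidative lactonisation of a 1,4-diol, the C9 carbinol is oxidised to the ketone in the same flask, and the ester comes from the 5β-alcohol and (R)-2-methylbutanoic acid.
2. The 5β-alcohol comes from hydroxyl-directed reduction of the 2-acyl-2-hydroxycycloheptanone 15.
3. The seven-membered ring comes from an α-ketol ring enlargement of cyclohexyl hydroxy-1,2-dione 14, in which C10 shifts from C5 to C1.
4. The key bond C1–C5 joins two carbonyl carbons: lithiated (E)-1-diazopent-3-en-2-one, an acyl-anion equivalent of the 2-oxopent-3-enoyl unit, adds to the hindered cyclohexanone 7.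
5. Ketone 7 comes from (S)-carvone by β-borylation/oxidation, α′-hydroxylation and allylic oxidation. Ring order: six-membered carbocycle (carvone), then seven-membered carbocycle, then lactone.

Assumption: (S)-(+)-carvone, (E)-pent-3-en-2-one and (R)-2-methylbutanoic acid are bought as single isomers; C5 of (S)-carvone becomes C7 of the target.
Labels: ring atoms are C1 (carbinol carbon bearing the butenoyl group), C5 (acyloxy carbon), C6 and C7 (lactone O–CH and C–CH), C8 (CH2), C9 (ring ketone), C10 (CH–CH3); α is the face of H-7; the cyclohexane precursors (ring C5–C10) carry the same labels.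

Step 1
Reactants: 1 (S)-(+)-carvone
Product: 3 (2S,3S,5S)-3-hydroxy-2-methyl-5-(prop-1-en-2-yl)cyclohexan-1-one, via β-boryl ketone 2 (not isolated)
Conditions: B2pin2, CuCl (3 mol %), DPEphos (3 mol %), NaOtBu (9 mol %), MeOH, THF, rt; then NaBO3·4H2O, THF/H2O, rt
Reagents that add atoms: bis(pinacolato)diboron, CC1(C)OB(OC1(C)C)B1OC(C)(C)C(C)(C)O1 (boron of 2); NaBO3 (sodium perborate), [Na+].[O-]OB=O (oxygen at C9)
Why: Copper-catalysed conjugate borylation (Yun β-boration) followed by perborate oxidation with retention puts boron, then oxygen, on C9 anti to the isopropenyl group (9α-O), and the enolisable C10 settles in the mildly basic work-up as the equatorial 10α-methyl epimer.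

Step 2
Reactants: 3 (2S,3S,5S)-3-hydroxy-2-methyl-5-(prop-1-en-2-yl)cyclohexan-1-one
Product: 5 (2S,3S,5R,6R)-3,6-dihydroxy-2-methyl-5-(prop-1-en-2-yl)cyclohexan-1-one, via dilithium enolate alkoxide 4 (not isolated)
Conditions: LiN(iPr)2 (2.2 equiv), THF, −78 °C; 2-(phenylsulfonyl)-3-phenyloxaziridine, −78 °C; AcOH
Reagents that add atoms: LiN(iPr)2, [Li]N(C(C)C)C(C)C (lithium of 4); 2-(phenylsulfonyl)-3-phenyloxaziridine, O=S(=O)(c1ccccc1)N1OC1c1ccccc1 (oxygen at C6)
Why: Kinetic deprotonation at the unhindered C6 methylene and Davis oxaziridine hydroxylation of the enolate anti to the adjacent isopropenyl group give the 6α-hydroxyl, which is trans to C7 and also the thermodynamic diequatorial arrangement.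

Step 3
Reactants: 5 (2S,3S,5R,6R)-3,6-dihydroxy-2-methyl-5-(prop-1-en-2-yl)cyclohexan-1-one
Product: 6 (2S,3S,5R,6R)-3,6-dihydroxy-5-(3-hydroxyprop-1-en-2-yl)-2-methylcyclohexan-1-one
Conditions: SeO2 (0.3 equiv), tBuOOH, CH2Cl2, rt
Reagents that add atoms: tert-butyl hydroperoxide, CC(C)(C)OO (terminal oxidant; the oxygen is delivered through SeO2, O=[Se]=O)
Why: Sharpless SeO2/tBuOOH allylic oxidation (ene reaction, then [2,3]-shift) converts the methyl of the electron-rich 1,1-disubstituted alkene into the primary allylic alcohol without touching a stereocenter.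

Step 4
Reactants: 6 (2S,3S,5R,6R)-3,6-dihydroxy-5-(3-hydroxyprop-1-en-2-yl)-2-methylcyclohexan-1-one
Product: 7 (2S,3S,5R,6R)-3,6-bis(tert-butyldimethylsilyloxy)-5-[3-(tert-butyldimethylsilyloxy)prop-1-en-2-yl]-2-methylcyclohexan-1-one
Conditions: TBSOTf, 2,6-lutidine, CH2Cl2, −78 to 0 °C
Reagents that add atoms: tert-butyldimethylsilyl triflate, CC(C)(C)[Si](C)(C)OS(=O)(=O)C(F)(F)F
Why: Exhaustive silylation removes every acidic O–H before the carbanion step and places a bulky axial 9α-OTBS group over the α-face of the ketone, with the isopropenyl-derived group, 6-OTBS and 10-CH3 all equatorial.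

Step 5
Reactants: 8 (E)-pent-3-en-2-one
Product: 11 (E)-1-diazopent-3-en-2-one, via lithium dienolate 9 (not isolated), via trifluoroacetyl diketone 10 (not isolated)
Conditions: LiN(SiMe3)2, THF, −78 °C; CF3CO2CH2CF3; then MsN3, Et3N, H2O, MeCN, rt
Reagents that add atoms: LiN(SiMe3)2, [Li]N([Si](C)(C)C)[Si](C)(C)C (lithium of 9); 2,2,2-trifluoroethyl trifluoroacetate, O=C(OCC(F)(F)F)C(F)(F)F (trifluoroacetyl group of 10); methanesulfonyl azide, CS(=O)(=O)N=[N+]=[N-] (N2 of 11)
Why: Danheiser detrifluoroacetylative diazo transfer (kinetic α′-trifluoroacetylation, then Regitz-type transfer with loss of the trifluoroacetyl group) is the standard route to α′-diazo enones and leaves the (E)-alkene untouched.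

Step 6
Reactants: 7 (2S,3S,5R,6R)-3,6-bis(tert-butyldimethylsilyloxy)-5-[3-(tert-butyldimethylsilyloxy)prop-1-en-2-yl]-2-methylcyclohexan-1-one; 11 (E)-1-diazopent-3-en-2-one
Product: 13 diazo carbinol (E)-1-diazo-1-[(1R,2S,3S,5R,6R)-tris-silyloxy-1-hydroxy-2-methylcyclohexyl]pent-3-en-2-one, via lithiated diazoketone 12 (not isolated)
Conditions: 11, LiN(iPr)2, THF, −78 °C; then 7, −78 °C; AcOH, −78 °C
Reagents that add atoms: LiN(iPr)2, [Li]N(C(C)C)C(C)C (lithium of 12 only)
Why: Aldol-type addition of the lithiated diazoketone, whose diazo carbon is a masked carbonyl carbon and thus an acyl-anion equivalent of the (E)-2-oxopent-3-enoyl unit, joins the two carbonyl carbons C1 and C5, and the nucleophile enters equatorially from the β-face because the axial 9α-OTBS group blocks axial attack, which sets the C5 carbinol (C1 β, OH α).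

Step 7
Reactants: 13 diazo carbinol
Product: 15 ring-expanded 2-[(E)-but-2-enoyl]-2-hydroxycycloheptanone (ketone at C5; 1α-OH; 1β-butenoyl; 6α-OTBS; 9α-OTBS; 10α-CH3; 7β side chain), via hydroxy dione 14 (not isolated)
Conditions: dimethyldioxirane, acetone/CH2Cl2, −40 to 0 °C; evaporate; Cu(OTf)2 (10 mol %), CH2Cl2, 0 °C to rt
Reagents that add atoms: dimethyldioxirane, CC1(C)OO1
Why: Proposed new method: dioxirane oxidation of the diazo group (known for α-diazo ketones) unmasks the vicinal dione, whose Lewis-acid-bound cisoid hydroxy ketone array then undergoes an α-ketol (acyloin) rearrangement (closest precedents: Lewis-acid-catalysed rearrangement of β-hydroxy-α-diketones to α-hydroxy-β-diketones and the D-homoannulation of 17-hydroxy-20-keto steroids) in which the more electron-rich C10, not the silyloxy-bearing C6, migrates with retention from C5 to the C1 carbonyl, so that the 1,2-dione strain is relieved, the ring grows to seven and the C5 configuration is transferred to C1 (OH α, butenoyl β).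

Step 8
Reactants: 15 ring-expanded 2-[(E)-but-2-enoyl]-2-hydroxycycloheptanone
Product: 16 1α,5β-diol (C5 ketone reduced; all else as in 15)
Conditions: Me4NBH(OAc)3, MeCN/AcOH, −30 °C
Reagents that add atoms: none
Why: Hydroxyl-directed triacetoxyborohydride reduction (Saksena–Evans type) delivers hydride from the boron bound to the 1α-oxygen onto the α-face of the more electrophilic, non-conjugated C5 ketone, giving the anti diol (5β-OH) and leaving the enone ketone alone.

Step 9
Reactants: 16 1α,5β-diol; 17 (R)-2-methylbutanoic acid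
Product: 19 5β-[(R)-2-methylbutanoyloxy] tris-silyl ether, via mixed anhydride 18 (not isolated)
Conditions: 17, 2,4,6-trichlorobenzoyl chloride, Et3N, THF, rt; then 16, DMAP, toluene, rt to 40 °C
Reagents that add atoms: 2,4,6-trichlorobenzoyl chloride, O=C(Cl)c1c(Cl)cc(Cl)cc1Cl (aroyl group of 18 only)
Why: Yamaguchi esterification acylates the only secondary hydroxyl (the tertiary C1–OH is inert) through the mixed anhydride under conditions that leave the α-stereocenter of the acid unchanged, so the (R)-configuration of 17 is carried over.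

Step 10
Reactants: 19 5β-[(R)-2-methylbutanoyloxy] tris-silyl ether
Product: 20 tetraol ester (free 1α-OH, 6α-OH, 9α-OH and allylic CH2OH)
Conditions: HF·pyridine, pyridine, THF, 0 °C to rt
Reagents that add atoms: none
Why: Fluoride-driven cleavage of the three silyl ethers under mildly acidic buffered conditions avoids the acyl migration, retro-aldol and α-ketol shifts that basic fluoride would invite in this hydroxy ketone array.

Step 11
Reactants: 20 tetraol ester
Product: 24 target CNP0153197.3, via hydroxy enal 21 (not isolated), via lactol 22 (not isolated), via C9-hydroxy lactone 23 (not isolated)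
Conditions: TEMPO (20 mol %), PhI(OAc)2, CH2Cl2, rt; then Dess–Martin periodinane, pyridine, rt
Reagents that add atoms: none
Why: TEMPO/PhI(OAc)2 oxidises only the primary allylic alcohol, the enal is trapped by the trans 6α-hydroxyl as a lactol that is oxidised on to the trans-fused α-methylene lactone (oxidative lactonisation of a 1,4-diol), and Dess–Martin periodinane then turns the remaining secondary C9 carbinol into the ketone without epimerising C10, whose α-methyl (anti to the butenoyl group) should also be the thermodynamic epimer.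

**Compound list**
1 | (S)-(+)-carvone, (5S)-2-methyl-5-(prop-1-en-2-yl)cyclohex-2-en-1-one | CC1=CC[C@@H](CC1=O)C(C)=C | starting material
2 | (2S,3S,5S)-2-methyl-5-(prop-1-en-2-yl)-3-(4,4,5,5-tetramethyl-1,3,2-dioxaborolan-2-yl)cyclohexan-1-one (boron trans to isopropenyl) | C[C@@H]1C(=O)C[C@@H](C(C)=C)C[C@@H]1B2OC(C)(C)C(C)(C)O2 | intermediate
3 | (2S,3S,5S)-3-hydroxy-2-methyl-5-(prop-1-en-2-yl)cyclohexan-1-one (OH trans to isopropenyl, cis to methyl) | C[C@@H]1C(=O)C[C@@H](C(C)=C)C[C@@H]1O | intermediate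
4 | dilithium enolate alkoxide of 3 (C5=C6 enolate, 9-OLi) | C[C@@H]1C(O[Li])=C[C@@H](C(C)=C)C[C@@H]1O[Li] | intermediate
5 | (2S,3S,5R,6R)-3,6-dihydroxy-2-methyl-5-(prop-1-en-2-yl)cyclohexan-1-one (both OH trans to isopropenyl) | C[C@@H]1C(=O)[C@H](O)[C@@H](C(C)=C)C[C@@H]1O | intermediate
6 | (2S,3S,5R,6R)-3,6-dihydroxy-5-(3-hydroxyprop-1-en-2-yl)-2-methylcyclohexan-1-one | C[C@@H]1C(=O)[C@H](O)[C@@H](C(CO)=C)C[C@@H]1O | intermediate
7 | (2S,3S,5R,6R)-3,6-bis(tert-butyldimethylsilyloxy)-5-[3-(tert-butyldimethylsilyloxy)prop-1-en-2-yl]-2-methylcyclohexan-1-one | C[C@@H]1C(=O)[C@H](O[Si](C)(C)C(C)(C)C)[C@@H](C(CO[Si](C)(C)C(C)(C)C)=C)C[C@@H]1O[Si](C)(C)C(C)(C)C | intermediate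
8 | (E)-pent-3-en-2-one | C/C=C/C(C)=O | starting material
9 | lithium (E)-penta-1,3-dien-2-olate | C/C=C/C(O[Li])=C | intermediate
10 | (E)-1,1,1-trifluorohept-5-ene-2,4-dione | C/C=C/C(=O)CC(=O)C(F)(F)F | intermediate
11 | (E)-1-diazopent-3-en-2-one | C/C=C/C(=O)C=[N+]=[N-] | intermediate
12 | (E)-1-diazo-1-lithiopent-3-en-2-one | C/C=C/C(=O)C([Li])=[N+]=[N-] | intermediate
13 | (E)-1-diazo-1-[(1R,2S,3S,5R,6R)-3,6-bis(tert-butyldimethylsilyloxy)-5-[3-(tert-butyldimethylsilyloxy)prop-1-en-2-yl]-1-hydroxy-2-methylcyclohexyl]pent-3-en-2-one (new C–C bond β, OH α) | C[C@@H]1[C@@](O)(C(=[N+]=[N-])C(=O)/C=C/C)[C@H](O[Si](C)(C)C(C)(C)C)[C@@H](C(CO[Si](C)(C)C(C)(C)C)=C)C[C@@H]1O[Si](C)(C)C(C)(C)C | intermediate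
14 | (E)-1-[(1S,2S,3S,5R,6R)-3,6-bis(tert-butyldimethylsilyloxy)-5-[3-(tert-butyldimethylsilyloxy)prop-1-en-2-yl]-1-hydroxy-2-methylcyclohexyl]pent-3-ene-1,2-dione | C[C@@H]1[C@@](O)(C(=O)C(=O)/C=C/C)[C@H](O[Si](C)(C)C(C)(C)C)[C@@H](C(CO[Si](C)(C)C(C)(C)C)=C)C[C@@H]1O[Si](C)(C)C(C)(C)C | intermediate
15 | 2-[(E)-but-2-enoyl]-4,7-bis(tert-butyldimethylsilyloxy)-6-[3-(tert-butyldimethylsilyloxy)prop-1-en-2-yl]-2-hydroxy-3-methylcycloheptan-1-one; in the labels above: C5 ketone, 1α-OH, 1β-butenoyl, 6α-OTBS, 7β side chain, 9α-OTBS, 10α-CH3 | C=C(CO[Si](C)(C)C(C)(C)C)[C@H]1C[C@H](O[Si](C)(C)C(C)(C)C)[C@H](C)[C@@](O)(C(=O)/C=C/C)C(=O)[C@@H]1O[Si](C)(C)C(C)(C)C | intermediate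
16 | 15 with the C5 ketone reduced to the 5β-alcohol (1α,5β-diol, trans) | C=C(CO[Si](C)(C)C(C)(C)C)[C@H]1C[C@H](O[Si](C)(C)C(C)(C)C)[C@H](C)[C@@](O)(C(=O)/C=C/C)[C@@H](O)[C@@H]1O[Si](C)(C)C(C)(C)C | intermediate
17 | (R)-2-methylbutanoic acid | CC[C@@H](C)C(=O)O | starting material
18 | (R)-2-methylbutanoic 2,4,6-trichlorobenzoic anhydride | CC[C@@H](C)C(=O)OC(=O)c1c(Cl)cc(Cl)cc1Cl | intermediate
19 | 16 esterified at the 5β-oxygen with (R)-2-methylbutanoic acid | C=C(CO[Si](C)(C)C(C)(C)C)[C@H]1C[C@H](O[Si](C)(C)C(C)(C)C)[C@H](C)[C@@](O)(C(=O)/C=C/C)[C@@H](OC(=O)[C@H](C)CC)[C@@H]1O[Si](C)(C)C(C)(C)C | intermediate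
20 | tetraol ester: 19 with all three silyl groups removed (1α-OH, 6α-OH, 9α-OH, allylic CH2OH) | C=C(CO)[C@H]1C[C@H](O)[C@H](C)[C@@](O)(C(=O)/C=C/C)[C@@H](OC(=O)[C@H](C)CC)[C@@H]1O | intermediate
21 | hydroxy enal: 20 with the allylic CH2OH oxidised to the 2-substituted acrolein | C=C(C=O)[C@H]1C[C@H](O)[C@H](C)[C@@](O)(C(=O)/C=C/C)[C@@H](OC(=O)[C@H](C)CC)[C@@H]1O | intermediate
22 | lactol: trans-fused 2-hydroxy-3-methylidene-tetrahydrofuran formed from the enal and the 6α-OH (anomer mixture), 9α-OH free | C=C1C(O)O[C@@H]2[C@@H]1C[C@H](O)[C@H](C)[C@@](O)(C(=O)/C=C/C)[C@H]2OC(=O)[C@H](C)CC | intermediate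
23 | C9-hydroxy lactone: the target with a 9α-OH in place of the C9 ketone | C=C1C(=O)O[C@@H]2[C@@H]1C[C@H](O)[C@H](C)[C@@](O)(C(=O)/C=C/C)[C@H]2OC(=O)[C@H](C)CC | intermediate
24 | CNP0153197.3: trans-fused α-methylene-γ-lactone on a cycloheptanone; 1α-OH, 1β-(E)-but-2-enoyl, 5β-O-(R)-2-methylbutanoyl, 6α-O (lactone), 7β-C, C9 ketone, 10α-CH3 (C1 S, C5 S, C6 R, C7 R, C10 R) | C=C1C(=O)O[C@@H]2[C@@H]1CC(=O)[C@H](C)[C@@](O)(C(=O)/C=C/C)[C@H]2OC(=O)[C@H](C)CC | target

**Step count and risks**
Total steps: 11. Longest linear sequence: 10 steps (1 to 24 through steps 1–4 and 6–11; step 5 is the side branch).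

Step 6 is a risk because ketone 7 is flanked by two substituted carbons, so the lithiated diazoketone may add slowly, enolise the ketone, or attack the wrong face. The fallback sets out from 7: the cerium acetylide of (E)-pent-3-en-1-yne (nBuLi, CeCl3, THF, −78 °C), a slimmer and less basic nucleophile whose two alkyne carbons are the masked dione, gives the enynyl carbinol F1. Gold-catalysed double oxidation of the alkyne (Ph3PAuNTf2, 2,6-dichloropyridine N-oxide, 1,2-dichloroethane) then gives the hydroxy dione 14, where the route is rejoined for the rearrangement half of step 7.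

Step 7 is a risk because C6 could migrate in place of C10, the tertiary hydroxyl could add to the enone (6-endo oxa-Michael), or the rearrangement could pass through the transoid conformer and give the C1 epimer. The fallback sets out from 13: Rh2(OAc)4 (1 mol %, CH2Cl2) forms the rhodium carbenoid, and the 1,2-shift of C10 with loss of nitrogen (Nagao–Pellicciari-type ring enlargement) gives the enolised 2-acylcycloheptanone F2. Cerium-catalysed aerobic α-hydroxylation of this 1,3-diketone (CeCl3·7H2O, O2, iPrOH) returns to 15; C1 is then set by approach control and the epimers are separated.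

Step 8 is a risk because the enone ketone is also α to the directing hydroxyl, so it may be reduced as well, or the hydride may be delivered to the wrong face.

**Further compounds**
F1 | step 6 | enynyl carbinol: 7 with a β-(E)-pent-3-en-1-ynyl group and an α-OH at C5 | C[C@@H]1[C@@](O)(C#C/C=C/C)[C@H](O[Si](C)(C)C(C)(C)C)[C@@H](C(CO[Si](C)(C)C(C)(C)C)=C)C[C@@H]1O[Si](C)(C)C(C)(C)C
F2 | step 7 | 2-[(E)-but-2-enoyl]-4,7-bis(tert-butyldimethylsilyloxy)-6-[3-(tert-butyldimethylsilyloxy)prop-1-en-2-yl]-3-methylcycloheptan-1-one (15 without the C1 hydroxyl; enolised, C1 undefined) | C=C(CO[Si](C)(C)C(C)(C)C)[C@H]1C[C@H](O[Si](C)(C)C(C)(C)C)[C@H](C)C(C(=O)/C=C/C)C(=O)[C@@H]1O[Si](C)(C)C(C)(C)C
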